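Assumption: 1-bromo-3,5-bis(benzyloxy)benzene (1) and 2-(tert-butyldimethylsilyl)-1,3-dithiane (12) are treated as catalogue chemicals; the arene is numbered C1 (carboxyl-bearing) to C6 (chain-bearing) and the chain C1'–C13'.

## Structural features

The target 22 has a single ring, a benzene carrying a carboxyl group at C1, hydroxyls at C2 and C4 and, at C6, an unbranched thirteen-carbon chain C1'–C13'. The chain is joined to the ring through the benzylic methylene C1' and carries secondary acetates at C2' and C12' (both R), separated by the nine methylenes C3'–C11'. The two stereocentres are ten bonds apart, so neither can direct the other and each has to come from its own enantiopure building block. The fragile points are the acetates (lost to strong base, acid or organometallics), the 2,4-dihydroxybenzoic acid (prone to decarboxylation on heating or in acid) and, above all, the relation between C2' and the C1 carboxyl carbon: a free C2' oxygen next to an acyl group at C1 closes to a six-membered lactone (a 3,4-dihydroisocoumarin). The real difficulty is therefore one of order, not of ring construction: a long chain with two remote stereocentres has to be joined, and the C2' acetate and the C1 carboxyl have to be installed so that they never meet as alcohol and ester. The key step exploits the fact that C2' is an oxygen-bearing carbon flanked by the methylene C3': this is the pattern left by a terminal epoxide (C2'–C3') opened at C3', and the alkoxide so formed sits 1,4 to a silyl group on C4', so that C4' can act as a carbanion twice, first towards C3' and, after silicon has moved to the C2' oxygen, towards C5'. A further help is the local symmetry of the 3,5-dioxygenated arene before the carboxyl carbon is present: the two positions ortho to the chain are equivalent.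

## Logic of the disconnections

22 back to 21: the two phenol O–benzyl bonds are cut last. Hydrogenolysis is neutral and runs at room temperature, so the free acid, the free phenols and the C2' acetate first coexist in the final product. The demand is that 21 holds no sulfur and nothing else that is reducible.

21 back to 20 and 19: the bond between C1 and the carboxyl carbon is cut. Because this carbon is added after the acetates are in place, no free C2' oxygen ever faces an acyl group at C1. The gain is that 19 has two equivalent ring positions ortho to the chain. The forward demand is an electrophilic formylation that goes ortho to the chain (para to one benzyloxy group) and not between the two benzyloxy groups, followed by an aldehyde oxidation that does not chlorinate the ring.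

19 back to 17 (through 18): the two O–acetyl bonds are exchanged for O–silyl bonds. Acetates cannot pass the organolithium chemistry, whereas silyl ethers can. The demand on the design is that the C12' oxygen of 11 carries the same silyl group that the key step places on the C2' oxygen, so that one fluoride treatment frees both.

17 back to 16: the two C4'–H bonds are replaced by C4'–S bonds. The plain methylene C4' is recognised as a masked dithiane carbon. The forward demand is a reductive desulfurization that spares the aryl benzyl ethers.

16 back to 12, 5 and 11: the bonds C3'–C4' and C4'–C5' are cut. This divides the chain into a three-carbon aryl epoxide holding C2', a one-carbon linchpin and a nine-carbon iodide holding C12', so each stereocentre comes from a separate small epoxide. The forward demand is ordered reactivity: the first anion must meet only the epoxide, the silyl shift must occur only on command, and the second anion must substitute at the primary iodide.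

5 back to 4, then to 1 and 2: the aryl–C1' bond is cut and the epoxide is traced to a chlorohydrin. C2' is thereby taken from 2 without any asymmetric step. The demand is that the arylmetal 3 attacks the epoxide CH2 of 2 and does not displace chloride, since that path would lead to the enantiomer.

11 back to 10, 9, then 6 and 7: the C–I bond is traced to C–Cl and the C10'–C11' bond is cut. C12' comes from 7, and the terminal chloride survives Grignard formation at the bromide end of 6. The demand is chemoselective magnesium insertion into C–Br and clean halide exchange at the end.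

## Other disconnections considered

Alternative 1: The cut runs through the arene itself, at C1–C2 and C5–C6, so the benzene ring would be grown on a finished chain. In the forward sense 1-methoxy-1,3-bis(trimethylsilyloxy)buta-1,3-diene A1 would be heated with benzyl (5R,15R)-5,15-diacetoxyhexadec-2-ynoate A2. A [4+2] cycloaddition in which the nucleophilic diene terminus (future C5) bonds to the ynoate β-carbon (future C6) would be followed by loss of the methoxy group and desilylating work-up to give benzyl 6-[(2R,12R)-2,12-diacetoxytridecyl]-2,4-dihydroxybenzoate A3. One hydrogenolysis would then give 22.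
- In its favour: the carboxyl carbon arrives inside the dienophile, so its position is fixed by the polarisation of both partners. No phenol protection and no aromatic substitution are needed, and only one step follows the key step. On regiochemical certainty at C1 and on end-game length this alternative is the better of the two.
- Against it: β-alkyl ynoates are sluggish dienophiles and would need prolonged heating with a diene that is thermally and hydrolytically labile. A2 has an acidic propargylic methylene between the alkyne and the acetoxy-bearing carbon, so isomerisation to an allenoate and expulsion of acetate would threaten C2'. A2 also contains the whole chain with both stereocentres, so the chain-joining problem is moved, not solved.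
- Comparison: on structure, neither key step makes a stereocentre. On mechanism, a thermal pericyclic step offers no handle for control, whereas the anion relay is timed by a cosolvent. On step economy the short end-game is offset by the synthesis of A2, so the two plans are judged roughly equal in length.

Alternative 2: The cut is at C1–C6 and C2–C3, with the ring made as a cyclohexane-1,3-dione and aromatised later. In the forward sense the anion of dibenzyl malonate A5 would add to the β-carbon of (3E,6R,16R)-6,16-bis(tert-butyldimethylsilyloxy)heptadec-3-en-2-one A4. The methyl ketone enolate would then close onto one ester by intramolecular Claisen condensation to give benzyl 2-[(2R,12R)-2,12-bis(tert-butyldimethylsilyloxy)tridecyl]-4,6-dioxocyclohexane-1-carboxylate A6, to be aromatised oxidatively.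
- In its favour: cheap reagents, no cryogenic organometallics, no sulfur and an unambiguous position for the carboxyl carbon. In regiochemical certainty and probably in scalability it is the equal or the better of the chosen plan.
- Against it: the alkoxide base can deprotonate the γ-methylene of A4 (future C1'), and the resulting dienolate can expel the silyloxy group from C2', erasing that stereocentre. Halogen-based aromatisation endangers silyl ethers and the electron-rich ring.
- The ordering problem is the most serious: the C1 ester exists before the acetates do. Exchanging silyl for acetyl would free the C2' hydroxyl beside that ester and invite lactonisation, and the free phenols would be acetylated too. Acetates carried from the start would not survive the alkoxide.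
- Comparison: the mechanism is classical carbonyl chemistry, as dependable in principle as the anion relay, but the structure forces a protecting-group conflict that the chosen plan does not have. At least four steps would follow the key step, and A4 still needs the full chain, so there is no saving in steps.

Alternative 3: The cut is at C6–C1' and at C1–carboxyl carbon, both made in one palladium-catalysed operation of the Catellani type on the arene. In the forward sense 2,4-bis(benzyloxy)-1-iodobenzene A7 would undergo oxidative addition to zerovalent palladium, insertion of the strained bicyclic alkene mediator and palladation of the C6–H bond. The palladacycle would be alkylated by (2R,12R)-1-iodotridecane-2,12-diyl diacetate A8 through a tetravalent palladium intermediate, and after extrusion of the mediator, alkoxycarbonylation at C1 would give benzyl 2,4-bis(benzyloxy)-6-[(2R,12R)-2,12-diacetoxytridecyl]benzoate A9. Global hydrogenolysis would give 22.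
- In its favour: this is the most convergent treatment of the arene. Both ring substituents are set by the position of iodine and the single free ortho C–H, and one step remains afterwards. On regiocontrol and on the number of steps after the key step it is better than the chosen plan.
- Against it: A8 is branched at the carbon next to the reacting CH2 and carries an acetoxy group there. The substitution-like oxidative addition to the palladacycle would be slowed, and any alkylpalladium species could lose acetate by β-elimination. Carbonylation of the arylpalladium (divalent palladium) before alkylation would give the unalkylated benzoate. A8 is itself labile (acetyl migration, epoxide formation) and requires the complete chain with both stereocentres.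
- Comparison: on structure both plans leave the stereocentres untouched. On mechanism a catalytic cycle with several competing exits stands against three stoichiometric, individually well-understood events. On overall step count the plans are about equal once the route to A8 is included.

Key step: step 6

## Route

Step 1
Reactants: 1 1-bromo-3,5-bis(benzyloxy)benzene; 2 (S)-epichlorohydrin
Product: 4 (S)-1-[3,5-bis(benzyloxy)phenyl]-3-chloropropan-2-ol, via arylmagnesium bromide 3 (not isolated)
Conditions: Mg, THF, 50 °C; then CuI (10 mol %), 2, THF, −40 → 0 °C; aq NH4Cl
Reagents that add atoms: none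
Why: Copper-catalysed opening of an epoxide by a Grignard reagent occurs by SN2 attack at the unsubstituted epoxide CH2 faster than displacement of chloride; the stereocentre of 2 is not a reacting centre and stays S, because CH2Cl still outranks the carbon that now bears the aryl group.

Step 2
Reactants: 4 (S)-1-[3,5-bis(benzyloxy)phenyl]-3-chloropropan-2-ol
Product: 5 (S)-2-[3,5-bis(benzyloxy)benzyl]oxirane
Conditions: K2CO3, MeOH, 0 °C → rt
Reagents that add atoms: none
Why: Intramolecular Williamson etherification (3-exo-tet) of the chlorohydrin; the alkoxide displaces chloride at the primary carbon, so the carbinol carbon is a spectator and its configuration (S) is carried over.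

Step 3
Reactants: 6 1-bromo-6-chlorohexane; 7 (R)-propylene oxide
Product: 9 (R)-9-chlorononan-2-ol, via 6-chlorohexylmagnesium bromide 8 (not isolated)
Conditions: Mg, THF, rt; then CuI (10 mol %), 7, THF, −30 → 0 °C; aq NH4Cl
Reagents that add atoms: none
Why: Magnesium inserts into C–Br far faster than into C–Cl, so the Grignard reagent keeps its terminal chloride; copper-catalysed SN2 opening of 7 at its CH2 leaves the methyl-bearing stereocentre untouched (R).

Step 4
Reactants: 9 (R)-9-chlorononan-2-ol
Product: 10 (R)-tert-butyl[(9-chlorononan-2-yl)oxy]dimethylsilane
Conditions: TBSCl, imidazole, DMF, rt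
Reagents that add atoms: tert-butyldimethylsilyl chloride, CC(C)(C)[Si](C)(C)Cl
Why: Standard imidazole-promoted silylation of a secondary alcohol; the silyl group is chosen to match the one that the key step places on the C2' oxygen, so that both are removed together later.

Step 5
Reactants: 10 (R)-tert-butyl[(9-chlorononan-2-yl)oxy]dimethylsilane
Product: 11 (R)-tert-butyl[(9-iodononan-2-yl)oxy]dimethylsilane
Conditions: NaI, NaHCO3 (cat.), 2-butanone, reflux
Reagents that add atoms: sodium iodide, [Na+].[I-]
Why: Finkelstein halide exchange at an unhindered primary chloride, driven by precipitation of NaCl; the buffered neutral medium leaves the silyl ether and the remote stereocentre alone.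

Step 6
Reactants: 12 2-(tert-butyldimethylsilyl)-1,3-dithiane; 5 (S)-2-[3,5-bis(benzyloxy)benzyl]oxirane; 11 (R)-tert-butyl[(9-iodononan-2-yl)oxy]dimethylsilane
Product: 16 2-[(2S)-3-[3,5-bis(benzyloxy)phenyl]-2-(tert-butyldimethylsilyloxy)propyl]-2-[(8R)-8-(tert-butyldimethylsilyloxy)nonyl]-1,3-dithiane, via lithiated silyl dithiane 13 (not isolated), via lithium alkoxide adduct 14 (not isolated), via relayed dithianyl anion 15 (not isolated)
Conditions: 12, t-BuLi, Et2O, −78 → −45 °C; 5, Et2O, −78 → −25 °C; then 11, HMPA, THF, −78 → 0 °C
Reagents that add atoms: none
Why: Deprotonation of 12 gives the silyl-stabilised anion 13, which opens epoxide 5 by SN2 attack at the unsubstituted C3' methylene to give alkoxide 14; in ether alone the lithium alkoxide is tightly aggregated and silicon stays on carbon. When HMPA is added with iodide 11, the O–Li ion pair loosens, oxygen attacks silicon through a five-membered pentacoordinate silicate, and the 1,4-Brook shift from carbon to oxygen releases the sulfur-stabilised carbanion 15, which is alkylated by the primary iodide (SN2) to form C4'–C5'. The closest known reaction type is the solvent-controlled anion-relay (Brook rearrangement) three-component coupling of 2-silyl-1,3-dithianes with an epoxide and a second electrophile, a known process in which alkyl halides are accepted terminating partners. No ring is closed (the dithiane ring is carried through unchanged) and no stereocentre is created: C2' is never a reacting centre and keeps the configuration of 5, reading S only because the dithiane carbon raises the priority of C3', and C12' is remote and untouched. The step needs regioselective opening at the epoxide CH2 (secured by the terminal epoxide and the bulky nucleophile), strict timing so that 13 meets only 5 and 15 meets only 11 (secured by withholding the polar cosolvent until the epoxide is consumed), and substitution over elimination at 11 (secured by the unbranched primary iodide and low temperature). The arene carries no carbonyl group at this stage, so alkoxide 14 has no intramolecular acceptor, and the benzyl ethers and the silyl ether of 11 are inert to the soft dithiane anions once a slight excess of 12 has consumed all t-BuLi.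

Step 7
Reactants: 16 2-[(2S)-3-[3,5-bis(benzyloxy)phenyl]-2-(tert-butyldimethylsilyloxy)propyl]-2-[(8R)-8-(tert-butyldimethylsilyloxy)nonyl]-1,3-dithiane
Product: 17 (2R,12R)-1-[3,5-bis(benzyloxy)phenyl]-2,12-bis(tert-butyldimethylsilyloxy)tridecane
Conditions: Raney Ni (W-2, washed neutral, acetone-deactivated), EtOH, rt
Reagents that add atoms: none
Why: Raney nickel hydrogenolysis of both C–S bonds (Mozingo-type desulfurization) turns C4' into a methylene; the deactivated neutral catalyst at room temperature is chosen to spare the aryl benzyl ethers and silyl ethers, and the C2' descriptor returns to R only because the priorities of C1' and C3' swap.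

Step 8
Reactants: 17 (2R,12R)-1-[3,5-bis(benzyloxy)phenyl]-2,12-bis(tert-butyldimethylsilyloxy)tridecane
Product: 19 (2R,12R)-1-[3,5-bis(benzyloxy)phenyl]tridecane-2,12-diyl diacetate, via free diol 18 (not isolated)
Conditions: TBAF, THF, rt → 40 °C; then Ac2O, pyridine, DMAP, 0 °C → rt
Reagents that add atoms: acetic anhydride, CC(=O)OC(C)=O
Why: Fluoride cleaves both Si–O bonds and DMAP-catalysed acylation with excess anhydride then esterifies both secondary alcohols in the same flask; no C–O bond at either stereocentre is broken, and no acyl group is yet present at C1, so the free C2' hydroxyl has nothing to lactonise onto.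

Step 9
Reactants: 19 (2R,12R)-1-[3,5-bis(benzyloxy)phenyl]tridecane-2,12-diyl diacetate
Product: 20 (2R,12R)-1-[3,5-bis(benzyloxy)-2-formylphenyl]tridecane-2,12-diyl diacetate
Conditions: POCl3, DMF, 0 → 70 °C; then aq NaOAc
Reagents that add atoms: N,N-dimethylformamide, CN(C)C=O; water, O
Why: Vilsmeier–Haack formylation of a 1-alkyl-3,5-dialkoxybenzene; the chloroiminium electrophile prefers the position para to one benzyloxy group and ortho to the chain (two equivalent sites) over the site between the two benzyloxy groups, and the acetates and benzyl ethers tolerate the reagent.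

Step 10
Reactants: 20 (2R,12R)-1-[3,5-bis(benzyloxy)-2-formylphenyl]tridecane-2,12-diyl diacetate
Product: 21 2,4-bis(benzyloxy)-6-[(2R,12R)-2,12-diacetoxytridecyl]benzoic acid
Conditions: NaClO2, NaH2PO4, 2-methyl-2-butene, t-BuOH/THF/H2O, 0 °C → rt
Reagents that add atoms: sodium chlorite, [Na+].[O-]Cl=O
Why: Pinnick oxidation converts the hindered aryl aldehyde to the acid at buffered pH without touching the acetates; the alkene scavenger removes hypochlorous acid before it can chlorinate the arene.

Step 11
Reactants: 21 2,4-bis(benzyloxy)-6-[(2R,12R)-2,12-diacetoxytridecyl]benzoic acid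
Product: 22 6-[(2R,12R)-2,12-diacetoxytridecyl]-2,4-dihydroxybenzoic acid (target)
Conditions: H2 (1 atm), Pd/C, EtOAc, rt
Reagents that add atoms: none
Why: Catalytic hydrogenolysis of the two aryl benzyl ethers under neutral, non-nucleophilic conditions; the acetates, the carboxylic acid and both stereocentres are inert, and the absence of acid, base and heat guards against lactonisation at C2' and decarboxylation.

## Compound list

1 | 1-bromo-3,5-bis(benzyloxy)benzene | Brc1cc(OCc2ccccc2)cc(OCc2ccccc2)c1 | starting material
2 | (S)-epichlorohydrin [(S)-2-(chloromethyl)oxirane] | ClC[C@@H]1CO1 | starting material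
3 | [3,5-bis(benzyloxy)phenyl]magnesium bromide | Br[Mg]c1cc(OCc2ccccc2)cc(OCc2ccccc2)c1 | intermediate, formed in the flask
4 | (S)-1-[3,5-bis(benzyloxy)phenyl]-3-chloropropan-2-ol | ClC[C@@H](O)Cc1cc(OCc2ccccc2)cc(OCc2ccccc2)c1 | intermediate
5 | (S)-2-[3,5-bis(benzyloxy)benzyl]oxirane | c1ccc(COc2cc(C[C@H]3CO3)cc(OCc3ccccc3)c2)cc1 | intermediate
6 | 1-bromo-6-chlorohexane | ClCCCCCCBr | starting material
7 | (R)-propylene oxide [(R)-2-methyloxirane] | C[C@@H]1CO1 | starting material
8 | (6-chlorohexyl)magnesium bromide | ClCCCCCC[Mg]Br | intermediate, formed in the flask
9 | (R)-9-chlorononan-2-ol | C[C@@H](O)CCCCCCCCl | intermediate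
10 | (R)-tert-butyl[(9-chlorononan-2-yl)oxy]dimethylsilane | ClCCCCCCC[C@@H](C)O[Si](C)(C)C(C)(C)C | intermediate
11 | (R)-tert-butyl[(9-iodononan-2-yl)oxy]dimethylsilane | ICCCCCCC[C@@H](C)O[Si](C)(C)C(C)(C)C | intermediate
12 | 2-(tert-butyldimethylsilyl)-1,3-dithiane | CC(C)(C)[Si](C)(C)C1SCCCS1 | starting material
13 | [2-(tert-butyldimethylsilyl)-1,3-dithian-2-yl]lithium | [Li]C1([Si](C)(C)C(C)(C)C)SCCCS1 | intermediate, formed in the flask
14 | lithium (2S)-1-[3,5-bis(benzyloxy)phenyl]-3-[2-(tert-butyldimethylsilyl)-1,3-dithian-2-yl]propan-2-olate | [Li]O[C@H](CC1([Si](C)(C)C(C)(C)C)SCCCS1)Cc1cc(OCc2ccccc2)cc(OCc2ccccc2)c1 | intermediate, formed in the flask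
15 | {2-[(2S)-3-[3,5-bis(benzyloxy)phenyl]-2-(tert-butyldimethylsilyloxy)propyl]-1,3-dithian-2-yl}lithium | CC(C)(C)[Si](C)(C)O[C@H](CC1([Li])SCCCS1)Cc1cc(OCc2ccccc2)cc(OCc2ccccc2)c1 | intermediate, formed in the flask
16 | 2-[(2S)-3-[3,5-bis(benzyloxy)phenyl]-2-(tert-butyldimethylsilyloxy)propyl]-2-[(8R)-8-(tert-butyldimethylsilyloxy)nonyl]-1,3-dithiane | CC(C)(C)[Si](C)(C)O[C@H](CC1(CCCCCCC[C@@H](C)O[Si](C)(C)C(C)(C)C)SCCCS1)Cc1cc(OCc2ccccc2)cc(OCc2ccccc2)c1 | intermediate
17 | (2R,12R)-1-[3,5-bis(benzyloxy)phenyl]-2,12-bis(tert-butyldimethylsilyloxy)tridecane | CC(C)(C)[Si](C)(C)O[C@H](CCCCCCCCC[C@@H](C)O[Si](C)(C)C(C)(C)C)Cc1cc(OCc2ccccc2)cc(OCc2ccccc2)c1 | intermediate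
18 | (2R,12R)-1-[3,5-bis(benzyloxy)phenyl]tridecane-2,12-diol | O[C@H](CCCCCCCCC[C@@H](C)O)Cc1cc(OCc2ccccc2)cc(OCc2ccccc2)c1 | intermediate, formed in the flask
19 | (2R,12R)-1-[3,5-bis(benzyloxy)phenyl]tridecane-2,12-diyl diacetate | CC(=O)O[C@H](CCCCCCCCC[C@@H](C)OC(C)=O)Cc1cc(OCc2ccccc2)cc(OCc2ccccc2)c1 | intermediate
20 | (2R,12R)-1-[3,5-bis(benzyloxy)-2-formylphenyl]tridecane-2,12-diyl diacetate | CC(=O)O[C@H](CCCCCCCCC[C@@H](C)OC(C)=O)Cc1cc(OCc2ccccc2)cc(OCc2ccccc2)c1C=O | intermediate
21 | 2,4-bis(benzyloxy)-6-[(2R,12R)-2,12-diacetoxytridecyl]benzoic acid | CC(=O)O[C@H](CCCCCCCCC[C@@H](C)OC(C)=O)Cc1cc(OCc2ccccc2)cc(OCc2ccccc2)c1C(=O)O | intermediate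
22 | 6-[(2R,12R)-2,12-diacetoxytridecyl]-2,4-dihydroxybenzoic acid | CC(=O)O[C@H](CCCCCCCCC[C@@H](C)OC(C)=O)Cc1cc(O)cc(O)c1C(=O)O | target

## Step count and least certain steps

Total: 11 steps. Longest linear sequence: 9 steps (steps 3, 4, 5, 6, 7, 8, 9, 10 and 11, from 6); the epoxide branch (steps 1 and 2) joins at step 6.

Step 6 (key step). Three things are most likely to go wrong:
- The hindered, fairly basic anion 13 may remove a benzylic proton of 5 and isomerise the epoxide to an allylic alkoxide instead of opening it.
- The silyl shift may occur before the cosolvent is added, so that the relayed anion consumes a second molecule of epoxide.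
- Alkylation of 15 may be incomplete, through protonation or through elimination at 11.

Replacing HMPA by DMPU is only a change of conditions. The fallback changes the approach to a stepwise linchpin that sets out from 5. The smaller and less basic 2-lithio-1,3-dithiane (from 1,3-dithiane and n-BuLi, THF, −30 °C) opens 5 to give (2S)-1-[3,5-bis(benzyloxy)phenyl]-3-(1,3-dithian-2-yl)propan-2-ol F1. Silylation (TBSCl, imidazole, DMF) gives 2-[(2S)-3-[3,5-bis(benzyloxy)phenyl]-2-(tert-butyldimethylsilyloxy)propyl]-1,3-dithiane F2. Deprotonation of F2 (t-BuLi, THF/HMPA, −78 °C) generates the same anion 15 directly, and alkylation with 11 returns to the route at 16.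

Step 7. The likely failures are partial hydrogenolysis of the aryl benzyl ethers on the nickel surface and incomplete C–S cleavage on a deactivated catalyst. The fallback sets out from 16 and removes sulfur hydrolytically instead. Dithiane hydrolysis (MeI, CaCO3, aqueous MeCN) gives (2S,12R)-1-[3,5-bis(benzyloxy)phenyl]-2,12-bis(tert-butyldimethylsilyloxy)tridecan-4-one F3. Condensation with tosylhydrazide gives N'-[(2S,12R)-1-[3,5-bis(benzyloxy)phenyl]-2,12-bis(tert-butyldimethylsilyloxy)tridecan-4-ylidene]-4-methylbenzenesulfonohydrazide F4. Reduction of the tosylhydrazone with catecholborane followed by NaOAc (CHCl3, reflux) deoxygenates C4' and returns to the route at 17.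

Step 9. The likely failures are imperfect site selectivity (attack between the two benzyloxy groups), slow reaction at the position flanked by the branched chain, and acetate loss on prolonged heating with the acidic reagent. The fallback sets out from 19 and introduces the carboxyl carbon by halogenation and carbonylation. Bromination with NBS (MeCN, 0 °C), which should favour the position para to a benzyloxy group, gives (2R,12R)-1-[3,5-bis(benzyloxy)-2-bromophenyl]tridecane-2,12-diyl diacetate F5. Palladium-catalysed benzyloxycarbonylation (Pd(OAc)2, Xantphos, CO, benzyl alcohol, Et3N, toluene, 100 °C) gives benzyl 2,4-bis(benzyloxy)-6-[(2R,12R)-2,12-diacetoxytridecyl]benzoate F6 (the same substance as A9). Hydrogenolysis of its three benzyl groups (H2, Pd/C, EtOAc) returns to the route at 22 and makes step 10 unnecessary.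

Step 1. The likely failures are erosion of enantiomeric purity through direct displacement of chloride by the arylmetal (which leads to the mirror-image epoxide after closure), and homocoupling of the Grignard reagent. The fallback sets out from 1 (through 3) and sets C2' by resolution instead of from 2. Allylation of 3 with allyl bromide gives 1-allyl-3,5-bis(benzyloxy)benzene F7. Epoxidation (mCPBA, NaHCO3, CH2Cl2) gives rac-2-[3,5-bis(benzyloxy)benzyl]oxirane F8. Hydrolytic kinetic resolution with the (S,S)-configured (salen)Co(OAc) complex (trivalent cobalt) and 0.55 equiv of water should leave the (S)-epoxide, which returns to the route at 5.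

## Further compounds

F1 | step 6 | (2S)-1-[3,5-bis(benzyloxy)phenyl]-3-(1,3-dithian-2-yl)propan-2-ol | O[C@H](CC1SCCCS1)Cc1cc(OCc2ccccc2)cc(OCc2ccccc2)c1
F2 | step 6 | 2-[(2S)-3-[3,5-bis(benzyloxy)phenyl]-2-(tert-butyldimethylsilyloxy)propyl]-1,3-dithiane | CC(C)(C)[Si](C)(C)O[C@H](CC1SCCCS1)Cc1cc(OCc2ccccc2)cc(OCc2ccccc2)c1
F3 | step 7 | (2S,12R)-1-[3,5-bis(benzyloxy)phenyl]-2,12-bis(tert-butyldimethylsilyloxy)tridecan-4-one | CC(C)(C)[Si](C)(C)O[C@H](CC(=O)CCCCCCC[C@@H](C)O[Si](C)(C)C(C)(C)C)Cc1cc(OCc2ccccc2)cc(OCc2ccccc2)c1
F4 | step 7 | N'-[(2S,12R)-1-[3,5-bis(benzyloxy)phenyl]-2,12-bis(tert-butyldimethylsilyloxy)tridecan-4-ylidene]-4-methylbenzenesulfonohydrazide | CC(C)(C)[Si](C)(C)O[C@H](CC(=NNS(=O)(=O)c1ccc(C)cc1)CCCCCCC[C@@H](C)O[Si](C)(C)C(C)(C)C)Cc1cc(OCc2ccccc2)cc(OCc2ccccc2)c1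
F5 | step 9 | (2R,12R)-1-[3,5-bis(benzyloxy)-2-bromophenyl]tridecane-2,12-diyl diacetate | CC(=O)O[C@H](CCCCCCCCC[C@@H](C)OC(C)=O)Cc1cc(OCc2ccccc2)cc(OCc2ccccc2)c1Br
F6 | step 9 | benzyl 2,4-bis(benzyloxy)-6-[(2R,12R)-2,12-diacetoxytridecyl]benzoate | CC(=O)O[C@H](CCCCCCCCC[C@@H](C)OC(C)=O)Cc1cc(OCc2ccccc2)cc(OCc2ccccc2)c1C(=O)OCc1ccccc1
F7 | step 1 | 1-allyl-3,5-bis(benzyloxy)benzene | C=CCc1cc(OCc2ccccc2)cc(OCc2ccccc2)c1
F8 | step 1 | rac-2-[3,5-bis(benzyloxy)benzyl]oxirane | C(C1CO1)c1cc(OCc2ccccc2)cc(OCc2ccccc2)c1
A1 | alternative 1 | 1-methoxy-1,3-bis(trimethylsilyloxy)buta-1,3-diene | COC(O[Si](C)(C)C)=CC(=C)O[Si](C)(C)C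
A2 | alternative 1 | benzyl (5R,15R)-5,15-diacetoxyhexadec-2-ynoate | CC(=O)O[C@H](CCCCCCCCC[C@@H](C)OC(C)=O)CC#CC(=O)OCc1ccccc1
A3 | alternative 1 | benzyl 6-[(2R,12R)-2,12-diacetoxytridecyl]-2,4-dihydroxybenzoate | CC(=O)O[C@H](CCCCCCCCC[C@@H](C)OC(C)=O)Cc1cc(O)cc(O)c1C(=O)OCc1ccccc1
A4 | alternative 2 | (3E,6R,16R)-6,16-bis(tert-butyldimethylsilyloxy)heptadec-3-en-2-one | CC(=O)/C=C/C[C@H](O[Si](C)(C)C(C)(C)C)CCCCCCCCC[C@@H](C)O[Si](C)(C)C(C)(C)C
A5 | alternative 2 | dibenzyl malonate | O=C(CC(=O)OCc1ccccc1)OCc1ccccc1
A6 | alternative 2 | benzyl 2-[(2R,12R)-2,12-bis(tert-butyldimethylsilyloxy)tridecyl]-4,6-dioxocyclohexane-1-carboxylate | CC(C)(C)[Si](C)(C)O[C@H](CCCCCCCCC[C@@H](C)O[Si](C)(C)C(C)(C)C)CC1CC(=O)CC(=O)C1C(=O)OCc1ccccc1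
A7 | alternative 3 | 2,4-bis(benzyloxy)-1-iodobenzene | Ic1ccc(OCc2ccccc2)cc1OCc1ccccc1
A8 | alternative 3 | (2R,12R)-1-iodotridecane-2,12-diyl diacetate | CC(=O)O[C@H](CCCCCCCCC[C@@H](C)OC(C)=O)CI
A9 | alternative 3 | benzyl 2,4-bis(benzyloxy)-6-[(2R,12R)-2,12-diacetoxytridecyl]benzoate | CC(=O)O[C@H](CCCCCCCCC[C@@H](C)OC(C)=O)Cc1cc(OCc2ccccc2)cc(OCc2ccccc2)c1C(=O)OCc1ccccc1
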